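With the furanone numbered O-1′, C-2′ (C=O), C-3′, C-4′, C-5′ (OCH2) and the carbinol as C-16, everything rests on the C-4′–C-5′ bond: the O-1′–C-5′ unit and the C-16 hydroxyl both hang on C-4′, a masked 2-methylidene-1,3-diol. A (bromomethyl)dimethylsilyl group on the C-16 oxygen of an (R)-propargylic alcohol carries C-5′ onto the internal alkyne carbon by 5-exo-dig radical cyclisation; Tamao oxidation of the temporary oxasilolane unveils the diol, and acrylate metathesis completes the furanone. A second temporary silicon tether to a sclareol-derived allylic alcohol and ring-closing metathesis then fix the Z-trisubstituted C-13/C-14 alkene.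

Key step: step 7

Atom labels: labdane numbering is used for the decalin (C-1 to C-10, ring alkene C-8/C-9) and the chain (C-11, C-12, C-13=C-14, C-15, C-16); the CH2OH carbon on C-13 is called C-13a.

Step 1
Reactants: 1 sclareol
Product: 2 8α-hydroxy-14,15-dinorlabdan-13-one
Conditions: KMnO4, MgSO4, acetone/H2O, 0 °C to rt
Reagents that add atoms: none
Why: Permanganate oxidative degradation of the vinyl carbinol (alkene cleavage, then oxidative decarboxylation of the α-hydroxy acid) should leave the C-13 methyl ketone, whose oxygen is the former C-13 hydroxyl, without touching the ring stereocentres.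

Step 2
Reactants: 2 8α-hydroxy-14,15-dinorlabdan-13-one
Product: 3 14,15-dinorlabd-8-en-13-one
Conditions: 57% aq. HI (cat.), benzene, 80 °C
Reagents that add atoms: none
Why: Acid-catalysed E1 dehydration of the tertiary C-8 alcohol under equilibrating conditions should funnel all alkene isomers (and any cyclic enol ether formed from the hydroxy ketone) to the tetrasubstituted C-8/C-9 alkene, the thermodynamic product; C-5 and C-10 cannot epimerise.

Step 3
Reactants: 3 14,15-dinorlabd-8-en-13-one
Product: 5 4-[(4aS,8aS)-2,5,5,8a-tetramethyl-3,4,4a,5,6,7,8,8a-octahydronaphthalen-1-yl]but-1-en-2-yl trifluoromethanesulfonate, via potassium enolate 4 (not isolated)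
Conditions: KN(SiMe3)2 (1.05 equiv), THF, −78 °C; then PhNTf2, −78 to 0 °C
Reagents that add atoms: N-phenylbis(trifluoromethanesulfonimide), O=S(=O)(N(c1ccccc1)S(=O)(=O)C(F)(F)F)C(F)(F)F
Why: Kinetic deprotonation by the hindered amide base occurs at the methyl group, and O-sulfonylation of the terminal enolate gives the 1-alken-2-yl triflate (kinetic enolate triflation); one equivalent of base avoids elimination to the alkyne.

Step 4
Reactants: 5 the enol triflate
Product: 6 2-methylidene-4-[(4aS,8aS)-2,5,5,8a-tetramethyl-3,4,4a,5,6,7,8,8a-octahydronaphthalen-1-yl]butan-1-ol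
Conditions: Bu3SnCH2OH, Pd(PPh3)4 (5 mol%), LiCl, 1,4-dioxane, 100 °C
Reagents that add atoms: (tributylstannyl)methanol, CCCC[Sn](CCCC)(CCCC)CO
Why: Migita–Kosugi–Stille coupling: oxidative addition of the alkenyl triflate to zerovalent palladium, chloride exchange and selective transfer of the α-oxygenated CH2OH group from tin should deliver the 2-substituted allylic alcohol (C-13a installed).

Step 5
Reactants: 7 3-(trimethylsilyl)prop-2-ynal
Product: 10 (3R)-hex-5-en-1-yn-3-ol, via borinate 8 (not isolated), via silylated alkynol 9 (not isolated)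
Conditions: (+)-Ipc2B(allyl), Et2O, −78 °C; then 3 M NaOH, 30% H2O2, 0 °C to rt; then K2CO3, MeOH, rt
Reagents that add atoms: (+)-B-allyldiisopinocampheylborane, C=CCB([C@H]1C[C@H]2C[C@@H]([C@@H]1C)C2(C)C)[C@H]1C[C@H]2C[C@@H]([C@@H]1C)C2(C)C
Why: Brown asymmetric allylboration through a chair six-membered transition state with the alkynyl group equatorial; by the established sense of induction the reagent derived from (−)-α-pinene should give the (R)-carbinol (C-16), and the basic work-up oxidises the borinate and cleaves the C(sp)–Si bond.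

Step 6
Reactants: 10 (3R)-hex-5-en-1-yn-3-ol
Product: 11 (bromomethyl)[(3R)-hex-5-en-1-yn-3-yloxy]dimethylsilane
Conditions: BrCH2SiMe2Cl, Et3N, DMAP (cat.), CH2Cl2, 0 °C
Reagents that add atoms: (bromomethyl)chlorodimethylsilane, C[Si](C)(Cl)CBr
Why: Base-mediated O-silylation of the secondary alcohol installs the temporary tether that carries the future C-5′; C-16 is not affected.

Step 7
Reactants: 11 (bromomethyl)[(3R)-hex-5-en-1-yn-3-yloxy]dimethylsilane
Product: 13 (3R)-2-methylidenehex-5-ene-1,3-diol, via oxasilolane 12 (not isolated)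
Conditions: Bu3SnH (1.3 equiv), AIBN (cat.), benzene (0.03 M), 80 °C; then KF, KHCO3, 30% H2O2, THF/MeOH, rt
Reagents that add atoms: hydrogen peroxide, OO
Why: The tributyltin radical abstracts bromine from 11 to give an α-silyl methyl radical that adds to the internal alkyne carbon (future C-4′), forming the C-4′–C-5′ bond and a 1,2-oxasilolane; the exocyclic vinyl radical is reduced by Bu3SnH, and fluoride-assisted peroxide oxidation then moves the ring CH2 from silicon to oxygen and cleaves the Si–O bond, so that C-5′ emerges as CH2OH beside the untouched C-16 hydroxyl. The closest known reaction type is the Nishiyama–Stork silicon-tethered radical cyclisation of (bromomethyl)dimethylsilyl propargyl ethers followed by Tamao–Fleming oxidation. The only ring closed is the five-membered oxasilolane, in the 5-exo-dig mode. No stereocentre is created: the terminal alkyne gives a methylidene group, and C-16 keeps its R configuration because its C–O bond is never broken. The step needs regioselectivity (internal over terminal alkyne carbon, enforced by the three-atom O–Si–C tether) and chemoselectivity (alkyne over the allyl group, and hydrogen transfer to the vinyl radical before it can add to the allyl alkene), which the fast 5-exo-dig closure and a tin hydride concentration near 0.03 M should secure.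

Step 8
Reactants: 13 (3R)-2-methylidenehex-5-ene-1,3-diol
Product: 14 (3R)-3-hydroxy-2-methylidenehex-5-en-1-yl prop-2-enoate
Conditions: acryloyl chloride (1.05 equiv), 2,4,6-collidine, CH2Cl2, −78 °C
Reagents that add atoms: acryloyl chloride, C=CC(=O)Cl
Why: Kinetically controlled O-acylation at low temperature with a hindered pyridine base should discriminate the primary allylic hydroxyl from the more hindered secondary C-16 hydroxyl (selective esterification).

Step 9
Reactants: 14 (3R)-3-hydroxy-2-methylidenehex-5-en-1-yl prop-2-enoate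
Product: 15 4-[(1R)-1-hydroxybut-3-en-1-yl]furan-2(5H)-one
Conditions: second-generation Grubbs catalyst RuCl2(=CHPh)(PCy3)(H2IMes) (5 mol%), CH2Cl2 (0.005 M), 40 °C
Reagents that add atoms: none
Why: Ring-closing metathesis between the acrylate and the 1,1-disubstituted alkene should close the five-membered unsaturated lactone with loss of ethylene; the terminal allyl group has no partner for a small ring, and high dilution disfavours its cross-metathesis.

Step 10
Reactants: 15 4-[(1R)-1-hydroxybut-3-en-1-yl]furan-2(5H)-one; 6 the allylic alcohol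
Product: 17 mixed diisopropylsilylene ketal of 15 (through O on C-16) and 6 (through O on C-13a), via chlorosilyl ether 16 (not isolated)
Conditions: iPr2SiCl2 (3 equiv), imidazole, CH2Cl2, 0 °C; volatiles removed under vacuum; then 6, imidazole, DMF, rt
Reagents that add atoms: dichlorodiisopropylsilane, CC(C)[Si](Cl)(Cl)C(C)C
Why: Stepwise nucleophilic substitution at silicon: the hindered secondary alcohol reacts once with excess dichlorosilane, and the remaining Si–Cl bond is then displaced by the primary allylic alcohol to give the unsymmetrical bis-alkoxysilane (temporary silicon tether).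

Step 11
Reactants: 17 the mixed silylene ketal
Product: 18 eight-membered cyclic silaketal (2,2-diisopropyl-1,3-dioxa-2-silacyclooct-5-ene; ring alkene C-13=C-14, furanone on C-16 (R), decalinyl-ethyl chain on C-13)
Conditions: second-generation Grubbs catalyst RuCl2(=CHPh)(PCy3)(H2IMes) (10 mol%), toluene (0.002 M), 80 °C
Reagents that add atoms: none
Why: Temporary silicon-tethered ring-closing metathesis: the ruthenium alkylidene formed at the terminal C-14 alkene closes onto the 1,1-disubstituted C-13 alkene, and the eight-membered ring can only hold a cis ring alkene, which places C-13a and C-15 on the same side (Z); the C-8/C-9 and furanone alkenes are inert.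

Step 12
Reactants: 18 the cyclic silaketal
Product: 19 4-[(1R,3Z)-1-hydroxy-4-(hydroxymethyl)-6-[(4aS,8aS)-2,5,5,8a-tetramethyl-3,4,4a,5,6,7,8,8a-octahydronaphthalen-1-yl]hex-3-en-1-yl]furan-2(5H)-one (target)
Conditions: HF·pyridine, pyridine, THF, 0 °C to rt
Reagents that add atoms: none
Why: Fluoride cleavage of both Si–O bonds (desilylation) should release the C-13a and C-16 hydroxyl groups without affecting the butenolide or the alkene geometry.

Compound list
1 | sclareol, (13R)-labd-14-ene-8α,13-diol | CC1(C)CCC[C@@]2(C)[C@H]1CC[C@@](C)(O)[C@@H]2CC[C@@](C)(O)C=C | starting material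
2 | 8α-hydroxy-14,15-dinorlabdan-13-one | CC1(C)CCC[C@@]2(C)[C@H]1CC[C@@](C)(O)[C@@H]2CCC(C)=O | intermediate
3 | 14,15-dinorlabd-8-en-13-one | CC1=C(CCC(C)=O)[C@@]2(C)CCCC(C)(C)[C@@H]2CC1 | intermediate
4 | potassium 4-[(4aS,8aS)-2,5,5,8a-tetramethyl-3,4,4a,5,6,7,8,8a-octahydronaphthalen-1-yl]but-1-en-2-olate | CC1=C(CCC(=C)[O-])[C@@]2(C)CCCC(C)(C)[C@@H]2CC1.[K+] | intermediate
5 | 4-[(4aS,8aS)-2,5,5,8a-tetramethyl-3,4,4a,5,6,7,8,8a-octahydronaphthalen-1-yl]but-1-en-2-yl trifluoromethanesulfonate | CC1=C(CCC(=C)OS(=O)(=O)C(F)(F)F)[C@@]2(C)CCCC(C)(C)[C@@H]2CC1 | intermediate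
6 | 2-methylidene-4-[(4aS,8aS)-2,5,5,8a-tetramethyl-3,4,4a,5,6,7,8,8a-octahydronaphthalen-1-yl]butan-1-ol | CC1=C(CCC(=C)CO)[C@@]2(C)CCCC(C)(C)[C@@H]2CC1 | intermediate
7 | 3-(trimethylsilyl)prop-2-ynal | C[Si](C)(C)C#CC=O | starting material
8 | bis(isopinocampheyl)borinate of (3R)-1-(trimethylsilyl)hex-5-en-1-yn-3-ol | C=CC[C@@H](OB([C@H]1C[C@H]2C[C@@H]([C@@H]1C)C2(C)C)[C@H]1C[C@H]2C[C@@H]([C@@H]1C)C2(C)C)C#C[Si](C)(C)C | intermediate
9 | (3R)-1-(trimethylsilyl)hex-5-en-1-yn-3-ol | C=CC[C@@H](O)C#C[Si](C)(C)C | intermediate
10 | (3R)-hex-5-en-1-yn-3-ol | C=CC[C@@H](O)C#C | intermediate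
11 | (bromomethyl)[(3R)-hex-5-en-1-yn-3-yloxy]dimethylsilane | C=CC[C@@H](O[Si](C)(C)CBr)C#C | intermediate
12 | (5R)-2,2-dimethyl-4-methylidene-5-(prop-2-en-1-yl)-1,2-oxasilolane | C=CC[C@@H]1C(=C)C[Si](C)(C)O1 | intermediate
13 | (3R)-2-methylidenehex-5-ene-1,3-diol | C=CC[C@@H](O)C(=C)CO | intermediate
14 | (3R)-3-hydroxy-2-methylidenehex-5-en-1-yl prop-2-enoate | C=CC[C@@H](O)C(=C)COC(=O)C=C | intermediate
15 | 4-[(1R)-1-hydroxybut-3-en-1-yl]furan-2(5H)-one | C=CC[C@@H](O)C1=CC(=O)OC1 | intermediate
16 | chlorodiisopropylsilyl ether of 15 (on the C-16 oxygen) | C=CC[C@@H](O[Si](Cl)(C(C)C)C(C)C)C1=CC(=O)OC1 | intermediate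
17 | mixed diisopropylsilylene ketal of 15 and 6 | CC1=C(CCC(=C)CO[Si](C(C)C)(C(C)C)O[C@H](CC=C)C3=CC(=O)OC3)[C@@]2(C)CCCC(C)(C)[C@@H]2CC1 | intermediate
18 | eight-membered cyclic silaketal, C-16 (R), ring alkene Z | CC1=C(CC/C4=C/C[C@H](C3=CC(=O)OC3)O[Si](C(C)C)(C(C)C)OC4)[C@@]2(C)CCCC(C)(C)[C@@H]2CC1 | intermediate
19 | 4-[(1R,3Z)-1-hydroxy-4-(hydroxymethyl)-6-[(4aS,8aS)-2,5,5,8a-tetramethyl-3,4,4a,5,6,7,8,8a-octahydronaphthalen-1-yl]hex-3-en-1-yl]furan-2(5H)-one | CC1=C(CC/C(=C/C[C@@H](O)C2=CC(=O)OC2)CO)[C@@]2(C)CCCC(C)(C)[C@@H]2CC1 | target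

Total step count: 12. Longest linear sequence: 8 steps (7 to 19, steps 5 to 12); the sclareol branch contributes steps 1 to 4 and joins at step 10.

Steps most likely to fail

Step 7. The α-silyl radical may take hydrogen from tin hydride before it cyclises, or abstract an allylic hydrogen from C-15. If the hydride concentration falls too low, the vinyl radical may instead add to the allyl alkene. The small, volatile intermediates are also easily lost. The fallback gives up the radical tether and builds the same bond by palladium chemistry, setting out from 10 and returning at 15 (steps 8 and 9 are then not needed). Double deprotonation of 10 with n-BuLi and carboxylation with CO2 should give (4R)-4-hydroxyhept-6-en-2-ynoic acid F1. Anti-hydroiodination with NaI in AcOH should give (2Z,4R)-4-hydroxy-3-iodohepta-2,6-dienoic acid F2, with iodine cis to the carboxyl group. Stille coupling of F2 with (tributylstannyl)methanol (Pd(PPh3)4, CuI, DMF) and spontaneous lactonisation of the resulting cis hydroxy acid should give 15.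

Step 9. The ruthenium carbene forms first at the unhindered terminal alkene and may be consumed in intermolecular cross-metathesis (oligomers) before the slower acrylate and 1,1-disubstituted alkene close the lactone. The fallback tethers before any metathesis, setting out from 14 and returning at 18. Treatment of 14 with iPr2SiCl2 and imidazole should give the chlorosilyl ether of the acrylate F3, and addition of 6 should give the tetraene silaketal F4, in which every alkene has an intramolecular partner. One treatment with the ruthenium catalyst in hot dilute toluene should then close the furanone and the eight-membered silaketal in the same operation.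

Step 10. Double substitution at silicon by the same alcohol would give symmetrical ketals, and the excess dichlorosilane with base may enolise and O-silylate the butenolide. The fallback uses a monofunctional silane and a base-free coupling, setting out from 15 and returning at 17. Chlorodiisopropylsilane (iPr2SiHCl) and imidazole should convert 15 into the isolable hydridosilyl ether F5, which cannot react twice. Dehydrogenative coupling of its Si–H bond with the primary alcohol 6, catalysed by Rh2(O2CC3F7)4 in CH2Cl2, should then give 17.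

Further compounds
F1 | step 7 | (4R)-4-hydroxyhept-6-en-2-ynoic acid | C=CC[C@@H](O)C#CC(=O)O
F2 | step 7 | (2Z,4R)-4-hydroxy-3-iodohepta-2,6-dienoic acid | C=CC[C@@H](O)/C(I)=C/C(=O)O
F3 | step 9 | (3R)-3-{[chlorodi(propan-2-yl)silyl]oxy}-2-methylidenehex-5-en-1-yl prop-2-enoate | C=CC[C@@H](O[Si](Cl)(C(C)C)C(C)C)C(=C)COC(=O)C=C
F4 | step 9 | mixed diisopropylsilylene ketal of acrylate 14 (C-16 oxygen) and alcohol 6 | CC1=C(CCC(=C)CO[Si](C(C)C)(C(C)C)O[C@H](CC=C)C(=C)COC(=O)C=C)[C@@]2(C)CCCC(C)(C)[C@@H]2CC1
F5 | step 10 | 4-[(1R)-1-{[di(propan-2-yl)silyl]oxy}but-3-en-1-yl]furan-2(5H)-one | C=CC[C@@H](O[SiH](C(C)C)C(C)C)C1=CC(=O)OC1
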